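**Strategy.** Everything rests on disconnecting the C2=C3 bond of quinone ring A (C1–C4, C4a, C8a): it is the only alkene of that ring, it is trisubstituted, and it carries the chiral side chain. Ring-closing metathesis of a diene diol forms this bond and closes ring A in a single operation; the precursor holds a vinyl carbinol arm and a 2-methylidene carbinol arm ortho to each other on ring B, with the (R)-silyloxy centre already in the second arm. Oxidation of both carbinols then gives the quinone. Ring B is carried as its bis(methoxymethyl) ether, so that the last unmasking is a mild hydrolysis to the (R)-alcohol 19, which is esterified at the end.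

Key step: step 9

Remark: the two carbinol centres made in steps 7 and 8 are carried as diastereomer mixtures, because step 10 turns both into carbonyl groups.

**Step 1**
Reactants: 1 2,5-dihydroxybenzaldehyde
Product: 2 2,5-bis(methoxymethoxy)benzaldehyde
Conditions: MOMCl (3 equiv), i-Pr2NEt (4 equiv), CH2Cl2, 0 °C to rt
Reagents that add atoms: chloromethyl methyl ether (MOMCl), COCCl
Why: O-Alkylation of both phenols with MOMCl and an amine base (methoxymethyl ether formation) is routine, and excess reagent also caps the hydrogen-bonded ortho phenol.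

**Step 2**
Reactants: 2 2,5-bis(methoxymethoxy)benzaldehyde
Product: 5 3,6-bis(methoxymethoxy)phthalaldehyde, via lithium amino alkoxide 3 (not isolated), via ortho-lithiated amino alkoxide 4 (not isolated)
Conditions: LiN(Me)CH2CH2NMe2 (1.1 equiv, from Me2NCH2CH2NHMe and n-BuLi), THF, −20 °C; n-BuLi (2.5 equiv), −20 °C; DMF (5 equiv), −78 °C to rt; aq. NH4Cl, 0 °C
Reagents that add atoms: N,N-dimethylformamide (DMF), CN(C)C=O
Why: Directed ortho-metalation of a benzaldehyde protected in situ as its α-amino alkoxide is known chemistry, lithiation should occur at C6 because that position lies between the chelating amino alkoxide and a MOM ether, and DMF formylation with mild hydrolysis then frees both aldehydes.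

**Step 3**
Reactants: 6 acrolein
Product: 8 2-bromoacrolein, via 2,3-dibromopropanal 7 (not isolated)
Conditions: Br2 (1.0 equiv), CH2Cl2, −78 to 0 °C; Et3N (1.05 equiv), 0 °C; used at once as a solution
Reagents that add atoms: bromine, BrBr
Why: Bromine addition to the enal followed by dehydrobromination of the dibromide with Et3N (bromination–elimination) is the standard access to α-bromo enals.

**Step 4**
Reactants: 8 2-bromoacrolein
Product: 10 (R)-2-bromohexa-1,5-dien-3-ol, via diisopinocampheylborinic ester 9 (not isolated)
Conditions: (+)-Ipc2BOMe [from (−)-α-pinene], CH2=CHCH2MgBr, Et2O, 0 °C to rt; 8, −78 °C; 3 M NaOH, 30% H2O2, 0 °C to rt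
Reagents that add atoms: allylmagnesium bromide, C=CC[Mg]Br; B-allyldiisopinocampheylborane (made from it in the flask, carries the allyl group), C=CCB([C@H]1C[C@H]2C[C@@H]([C@@H]1C)C2(C)C)[C@H]1C[C@H]2C[C@@H]([C@@H]1C)C2(C)C
Why: Brown asymmetric allylboration passes through a chair-like six-membered transition state in which the isopinocampheyl groups of the (−)-α-pinene series steer the allyl group to the Re face of the aldehyde, which sets the (R)-carbinol centre.

**Step 5**
Reactants: 10 (R)-2-bromohexa-1,5-dien-3-ol
Product: 11 (R)-[(2-bromohexa-1,5-dien-3-yl)oxy](tert-butyl)dimethylsilane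
Conditions: TBSCl (1.3 equiv), imidazole (2.5 equiv), DMF, rt
Reagents that add atoms: tert-butyldimethylsilyl chloride (TBSCl), CC(C)(C)[Si](C)(C)Cl
Why: Imidazole-promoted silylation of a secondary alcohol is routine and leaves the C–O bond of the stereocentre untouched.

**Step 6**
Reactants: 11 (R)-[(2-bromohexa-1,5-dien-3-yl)oxy](tert-butyl)dimethylsilane
Product: 12 (R)-[(2-bromo-6-methylhepta-1,5-dien-3-yl)oxy](tert-butyl)dimethylsilane
Conditions: second-generation Grubbs catalyst (H2IMes)(PCy3)Cl2Ru=CHPh (3 mol %), 2-methylbut-2-ene (20 equiv), CH2Cl2, 40 °C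
Reagents that add atoms: 2-methylbut-2-ene, CC=C(C)C
Why: Olefin cross-metathesis of a terminal alkene with excess 2-methylbut-2-ene is an established way to build a prenyl-type trisubstituted alkene, and the hindered, electron-poor 2-bromoalkene does not take part.

**Step 7**
Reactants: 12 (R)-[(2-bromo-6-methylhepta-1,5-dien-3-yl)oxy](tert-butyl)dimethylsilane, 5 3,6-bis(methoxymethoxy)phthalaldehyde
Product: 14 3-{(3R)-3-[(tert-butyldimethylsilyl)oxy]-6-methylhepta-1,5-dien-2-yl}-4,7-bis(methoxymethoxy)-1,3-dihydro-2-benzofuran-1-ol (lactol; diastereomer mixture), via alkenyllithium 13 (not isolated)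
Conditions: t-BuLi (2.05 equiv), Et2O, −78 °C; cannulated into 5 (1.2 equiv), THF, −78 °C; aq. NH4Cl
Reagents that add atoms: none
Why: Bromine–lithium exchange gives the 2-lithioalkene without touching the stereocentre, and after 1,2-addition to one aldehyde of the symmetric dialdehyde the new alkoxide closes onto the neighbouring aldehyde, so that the second carbonyl is masked against double addition.

**Step 8**
Reactants: 14 lactol
Product: 15 (3R)-3-[(tert-butyldimethylsilyl)oxy]-1-[2-(1-hydroxyprop-2-en-1-yl)-3,6-bis(methoxymethoxy)phenyl]-6-methyl-2-methylidenehept-5-en-1-ol (diene diol; carbinol diastereomer mixture)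
Conditions: CH2=CHMgBr (4 equiv), THF, −20 to 0 °C; aq. NH4Cl
Reagents that add atoms: vinylmagnesium bromide, C=C[Mg]Br
Why: Grignard addition to a lactol, which after deprotonation opens to the alkoxy aldehyde, is a known route from phthalaldehyde-derived lactols to unsymmetrical diols, and keeping the magnesium alkoxides cold avoids silyl migration.

**Step 9**
Reactants: 15 diene diol
Product: 16 2-{(1R)-1-[(tert-butyldimethylsilyl)oxy]-4-methylpent-3-en-1-yl}-5,8-bis(methoxymethoxy)-1,4-dihydronaphthalene-1,4-diol (carbinol diastereomer mixture)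
Conditions: second-generation Grubbs catalyst (H2IMes)(PCy3)Cl2Ru=CHPh (10 mol %), 1,4-benzoquinone (20 mol %), degassed CH2Cl2 (0.005 M), 40 °C
Reagents that add atoms: none
Why: The Ru=CHPh unit of the catalyst exchanges onto the monosubstituted vinyl group, the new alkylidene adds across the 2-methylidene group of the other arm to give a four-membered metallacycle, and cycloreversion releases ring A with its C2=C3 bond while ethylene escapes and drives the reaction. The closest known reaction type is ring-closing metathesis of ortho-bis(1-hydroxyallyl)arenes to 1,4-dihydronaphthalene-1,4-diols. Ring A (C1, C2, C3, C4, C4a, C8a) is closed as a six-membered carbocycle in which the two internal alkene carbons become C3 and C2 and both terminal CH2 groups are excised. No stereocentre is created: the (R)-silyloxy centre is a spectator, and the carbinol diastereomers all converge in step 10. The step needs chemoselectivity among three alkenes, which substitution and ring size secure, since the catalyst loads on the only monosubstituted alkene, six-membered closure onto the 1,1-disubstituted alkene is favoured, and the trisubstituted prenyl alkene could only close a four- or nine-membered ring. 1,4-Benzoquinone is added to suppress hydride-mediated (Ru–H) isomerization of the allylic carbinols, and acid is excluded so that the product does not dehydrate.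

**Step 10**
Reactants: 16 dihydronaphthalenediol
Product: 17 2-{(1R)-1-[(tert-butyldimethylsilyl)oxy]-4-methylpent-3-en-1-yl}-5,8-bis(methoxymethoxy)naphthalene-1,4-dione
Conditions: activated MnO2 (20 equiv), CH2Cl2, rt
Reagents that add atoms: none
Why: Both carbinols are benzylic and allylic at once, so manganese dioxide oxidation of activated alcohols should turn the ene-diol (directly or through the tautomeric naphthalene-1,4-diol) into the 1,4-naphthoquinone while the silyl ether, the MOM ethers and the prenyl alkene stay inert.

**Step 11**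
Reactants: 17 silyl-protected quinone
Product: 18 2-[(1R)-1-hydroxy-4-methylpent-3-en-1-yl]-5,8-bis(methoxymethoxy)naphthalene-1,4-dione
Conditions: HF·pyridine, pyridine, THF, 0 °C to rt
Reagents that add atoms: none
Why: Fluoride cleavage of the secondary TBS ether under buffered, weakly acidic conditions is compatible with the quinone and breaks only the Si–O bond, so the stereocentre is retained.

**Step 12**
Reactants: 18 bis(methoxymethyl)-protected quinone alcohol
Product: 19 5,8-dihydroxy-2-[(1R)-1-hydroxy-4-methylpent-3-en-1-yl]naphthalene-1,4-dione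
Conditions: 3 M aq. HCl–THF (1:3), rt, argon, dark
Reagents that add atoms: none
Why: Acid hydrolysis of the aryl MOM acetals should be easy here because each freed phenol is held by a hydrogen bond to a peri quinone carbonyl, and dilute aqueous acid at rt should be too weak to protonate the prenyl alkene or ionize the carbinol.

**Step 13**
Reactants: 19 5,8-dihydroxy-2-[(1R)-1-hydroxy-4-methylpent-3-en-1-yl]naphthalene-1,4-dione, 20 3,4-dimethylpent-3-enoic acid
Product: 21 (1R)-1-(5,8-dihydroxy-1,4-dioxo-1,4-dihydronaphthalen-2-yl)-4-methylpent-3-en-1-yl 3,4-dimethylpent-3-enoate (target)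
Conditions: DCC (1.6 equiv), DMAP (0.2 equiv), 20 (1.5 equiv), CH2Cl2, 0 °C to rt
Reagents that add atoms: none
Why: Steglich esterification should acylate the side-chain secondary alcohol selectively, because both phenols are tied up in strong hydrogen bonds to the quinone carbonyls, and the C–O bond of the stereocentre is not broken.

**Compound list**

1 | 2,5-dihydroxybenzaldehyde | O=Cc1cc(O)ccc1O | starting material
2 | 2,5-bis(methoxymethoxy)benzaldehyde | COCOc1ccc(OCOC)c(C=O)c1 | intermediate
3 | lithium [2,5-bis(methoxymethoxy)phenyl]{[2-(dimethylamino)ethyl](methyl)amino}methanolate (lithium amino alkoxide) | CN(C)CCN(C)C(O[Li])c1cc(OCOC)ccc1OCOC | intermediate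
4 | 6-lithio derivative of 3 (lithium on the ring carbon between the amino alkoxide carbon and a MOM ether) | CN(C)CCN(C)C(O[Li])c1c([Li])c(OCOC)ccc1OCOC | intermediate
5 | 3,6-bis(methoxymethoxy)phthalaldehyde (3,6-bis(methoxymethoxy)benzene-1,2-dicarbaldehyde) | COCOc1ccc(OCOC)c(C=O)c1C=O | intermediate
6 | acrolein (prop-2-enal) | C=CC=O | starting material
7 | 2,3-dibromopropanal (racemic) | BrCC(Br)C=O | intermediate
8 | 2-bromoacrolein (2-bromoprop-2-enal) | C=C(Br)C=O | intermediate
9 | (R)-2-bromohexa-1,5-dien-3-yl diisopinocampheylborinate (isopinocampheyl groups of the (−)-α-pinene series) | C=CC[C@@H](OB([C@H]1C[C@H]2C[C@@H]([C@@H]1C)C2(C)C)[C@H]1C[C@H]2C[C@@H]([C@@H]1C)C2(C)C)C(Br)=C | intermediate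
10 | (R)-2-bromohexa-1,5-dien-3-ol | C=CC[C@@H](O)C(Br)=C | intermediate
11 | (R)-[(2-bromohexa-1,5-dien-3-yl)oxy](tert-butyl)dimethylsilane | C=CC[C@@H](O[Si](C)(C)C(C)(C)C)C(Br)=C | intermediate
12 | (R)-[(2-bromo-6-methylhepta-1,5-dien-3-yl)oxy](tert-butyl)dimethylsilane | CC(C)=CC[C@@H](O[Si](C)(C)C(C)(C)C)C(Br)=C | intermediate
13 | {3-[(tert-butyldimethylsilyl)oxy]-6-methylhepta-1,5-dien-2-yl}lithium, configuration at C3 as in 12 | CC(C)=CC[C@@H](O[Si](C)(C)C(C)(C)C)C([Li])=C | intermediate
14 | 3-{(3R)-3-[(tert-butyldimethylsilyl)oxy]-6-methylhepta-1,5-dien-2-yl}-4,7-bis(methoxymethoxy)-1,3-dihydro-2-benzofuran-1-ol (diastereomer mixture at the two ring carbinol/acetal carbons) | CC(C)=CC[C@@H](O[Si](C)(C)C(C)(C)C)C(=C)C1OC(O)c2c(OCOC)ccc(OCOC)c21 | intermediate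
15 | (3R)-3-[(tert-butyldimethylsilyl)oxy]-1-[2-(1-hydroxyprop-2-en-1-yl)-3,6-bis(methoxymethoxy)phenyl]-6-methyl-2-methylidenehept-5-en-1-ol (carbinol diastereomer mixture) | CC(C)=CC[C@@H](O[Si](C)(C)C(C)(C)C)C(=C)C(O)c1c(OCOC)ccc(OCOC)c1C(O)C=C | intermediate
16 | 2-{(1R)-1-[(tert-butyldimethylsilyl)oxy]-4-methylpent-3-en-1-yl}-5,8-bis(methoxymethoxy)-1,4-dihydronaphthalene-1,4-diol (carbinol diastereomer mixture) | CC(C)=CC[C@@H](O[Si](C)(C)C(C)(C)C)C1=CC(O)c2c(OCOC)ccc(OCOC)c2C1O | intermediate
17 | 2-{(1R)-1-[(tert-butyldimethylsilyl)oxy]-4-methylpent-3-en-1-yl}-5,8-bis(methoxymethoxy)naphthalene-1,4-dione | CC(C)=CC[C@@H](O[Si](C)(C)C(C)(C)C)C1=CC(=O)c2c(OCOC)ccc(OCOC)c2C1=O | intermediate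
18 | 2-[(1R)-1-hydroxy-4-methylpent-3-en-1-yl]-5,8-bis(methoxymethoxy)naphthalene-1,4-dione | CC(C)=CC[C@@H](O)C1=CC(=O)c2c(OCOC)ccc(OCOC)c2C1=O | intermediate
19 | 5,8-dihydroxy-2-[(1R)-1-hydroxy-4-methylpent-3-en-1-yl]naphthalene-1,4-dione | CC(C)=CC[C@@H](O)C1=CC(=O)c2c(O)ccc(O)c2C1=O | intermediate
20 | 3,4-dimethylpent-3-enoic acid | CC(C)=C(C)CC(=O)O | starting material
21 | (1R)-1-(5,8-dihydroxy-1,4-dioxo-1,4-dihydronaphthalen-2-yl)-4-methylpent-3-en-1-yl 3,4-dimethylpent-3-enoate | CC(C)=CC[C@@H](OC(=O)CC(C)=C(C)C)C1=CC(=O)c2c(O)ccc(O)c2C1=O | target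

**Step count.** Total: 13 steps. Longest linear sequence: 11 steps (steps 3 to 13, from acrolein 6).

**Steps most likely to fail**

1. Step 9 (ring-closing metathesis). Closure onto the crowded 1,1-disubstituted alkene may be slow, so that hydride-mediated (Ru–H) isomerization of the free allylic carbinols to ketones, or dehydration of the product to a naphthol, takes over. Fallback: starting from 15, both carbinols are silylated (TMSCl, imidazole, CH2Cl2, 0 °C) to give the bis(trimethylsilyl) ether of the diene diol F1. Metathesis of this fully O-protected diene with the same catalyst in toluene at 80 °C should give the bis(trimethylsilyl) ether of the dihydronaphthalenediol F2. K2CO3 in MeOH at 0 °C then removes only the two trimethylsilyl groups, and the route is rejoined at 16.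

2. Step 7 (mono-addition of the alkenyllithium). Double addition to the symmetric dialdehyde may compete, or the alkenyllithium may be lost through elimination or silyl migration before it has added. Fallback: starting from 5, CH2=CHMgBr (1.0 equiv, THF, −78 °C) is added first, which should give the vinyl lactol 3-ethenyl-4,7-bis(methoxymethoxy)-1,3-dihydro-2-benzofuran-1-ol F3. This lactol is then treated at −78 to −20 °C with 13 (2.2 equiv, the first equivalent serving as base), which gives the diene diol directly, and the route is rejoined at 15.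

3. Step 13 (final esterification). Acylation of the phenols may compete, and the free naphthazarin may degrade under the basic activation conditions. Fallback: starting from 18, the Steglich esterification with 20 (DCC, DMAP, CH2Cl2, 0 °C) is run before the phenols are unmasked, which should give the bis(methoxymethyl)-protected ester F4. Hydrolysis of its two MOM ethers with 3 M aq. HCl in THF at rt then leads straight to 21.

**Further compounds**

F1 | step 9 | bis(trimethylsilyl) ether of 15, (3R)-3-[(tert-butyldimethylsilyl)oxy]-6-methyl-2-methylidene-1-(trimethylsilyloxy)-1-{3,6-bis(methoxymethoxy)-2-[1-(trimethylsilyloxy)prop-2-en-1-yl]phenyl}hept-5-ene | CC(C)=CC[C@@H](O[Si](C)(C)C(C)(C)C)C(=C)C(O[Si](C)(C)C)c1c(OCOC)ccc(OCOC)c1C(O[Si](C)(C)C)C=C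
F2 | step 9 | bis(trimethylsilyl) ether of 16, 2-{(1R)-1-[(tert-butyldimethylsilyl)oxy]-4-methylpent-3-en-1-yl}-5,8-bis(methoxymethoxy)-1,4-bis(trimethylsilyloxy)-1,4-dihydronaphthalene | CC(C)=CC[C@@H](O[Si](C)(C)C(C)(C)C)C1=CC(O[Si](C)(C)C)c2c(OCOC)ccc(OCOC)c2C1O[Si](C)(C)C
F3 | step 7 | 3-ethenyl-4,7-bis(methoxymethoxy)-1,3-dihydro-2-benzofuran-1-ol | C=CC1OC(O)c2c(OCOC)ccc(OCOC)c21
F4 | step 13 | (1R)-1-[5,8-bis(methoxymethoxy)-1,4-dioxo-1,4-dihydronaphthalen-2-yl]-4-methylpent-3-en-1-yl 3,4-dimethylpent-3-enoate | CC(C)=CC[C@@H](OC(=O)CC(C)=C(C)C)C1=CC(=O)c2c(OCOC)ccc(OCOC)c2C1=O
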